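**Retrosynthetic overview**
1. Ring B is closed last: C9–C8a by intramolecular Friedel–Crafts acylation of ring A, with the peri O-methyl group cleaved in the same flask.
2. The pyrrolidine-fused oxazolidine comes from a six-membered D-proline lactone by decarboxylative ring contraction; Cα first fixes C4, then C4 fixes the aminal carbon.
3. Ring C comes from a two-carbon ring expansion of a squarate-derived cyclobutenone: an aryl alkynoate is inserted into the C1–C4 bond and brings ring A, C4a, C10a, C10 and C9.
4. The cyclobutenone lactone is made from squaric acid, D-proline and MeLi; the alkynoate from resorcinol, ethynyltrimethylsilane and ethyl diazoacetate.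
5. Ring order: ring A, the pyrrolidine and the four-membered ring are bought; then lactone ring, ring C, oxazolidine, ring B.

Assumption: the target is made as the 9-keto-10H tautomer written in the SMILES; atoms are numbered as in phenanthrene (ring C = C1, C2, C3, C4, C4a, C10a; ring B = C4a, C4b, C8a, C9, C10, C10a; ring A = C4b to C8a) and Cα is the proline α-carbon.

Step 1
Reactants: 1 resorcinol
Product: 2 1,3-dimethoxybenzene
Conditions: MeI (2.5 equiv), K2CO3 (2.5 equiv), acetone, reflux
Reagents that add atoms: iodomethane, CI
Why: Williamson ether synthesis on both phenols under standard carbonate conditions; no stereocentre.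

Step 2
Reactants: 2 1,3-dimethoxybenzene
Product: 4 1-bromo-3,5-dimethoxybenzene, via arylboronate 3 (not isolated)
Conditions: [Ir(OMe)(cod)]2 (1 mol %), dtbpy (2 mol %), B2pin2 (0.55 equiv), THF, 80 °C; then CuBr2 (3 equiv), MeOH/H2O, 80 °C
Reagents that add atoms: CuBr2, Br[Cu]Br
Why: Iridium-catalysed aromatic C–H borylation is sterically controlled and takes the only C–H without an ortho substituent (C5), and copper-mediated bromodeboronation of 3 in the same flask gives the meta bromide.

Step 3
Reactants: 4 1-bromo-3,5-dimethoxybenzene, 5 ethynyltrimethylsilane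
Product: 7 1-ethynyl-3,5-dimethoxybenzene, via silylalkyne 6 (not isolated)
Conditions: PdCl2(PPh3)2 (2 mol %), CuI (4 mol %), Et3N, 70 °C (sealed); then K2CO3 (0.2 equiv), MeOH, rt
Reagents that add atoms: none
Why: Sonogashira coupling of the aryl bromide with the silyl-capped acetylene, then carbonate-catalysed methanolysis of the C–Si bond in the same flask.

Step 4
Reactants: 7 1-ethynyl-3,5-dimethoxybenzene, 8 ethyl diazoacetate
Product: 9 ethyl 4-(3,5-dimethoxyphenyl)but-3-ynoate
Conditions: CuI (5 mol %), MeCN, rt
Reagents that add atoms: none
Why: Copper-catalysed coupling of a terminal alkyne with a diazoacetate (copper acetylide, carbene migratory insertion, protonation) gives the 3-alkynoate under base-free conditions that do not isomerise it to the allenoate.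

Step 5
Reactants: 10 squaric acid
Product: 11 dimethyl squarate
Conditions: HC(OMe)3 (2.2 equiv), MeOH, reflux
Reagents that add atoms: methanol, CO; trimethyl orthoformate, COC(OC)OC
Why: Esterification of the vinylogous acid, driven by water removal with the orthoester.

Step 6
Reactants: 12 D-proline, 11 dimethyl squarate
Product: 14 methyl (R)-1-(2-methoxy-3,4-dioxocyclobut-1-en-1-yl)pyrrolidine-2-carboxylate, via D-proline methyl ester hydrochloride 13 (not isolated)
Conditions: SOCl2 (1.2 equiv), MeOH, 0 °C → reflux, evaporate; then 11 (1.0 equiv), Et3N (1.1 equiv), MeOH, 0 °C → rt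
Reagents that add atoms: methanol, CO
Why: Acid-chloride-mediated Fischer esterification of the amino acid, then addition–elimination of the secondary amine at one vinylogous ester carbon of the squarate, which stops at the monoamide; Cα is not touched.

Step 7
Reactants: 14 methyl (R)-1-(2-methoxy-3,4-dioxocyclobut-1-en-1-yl)pyrrolidine-2-carboxylate
Product: 16 cis-fused cyclobutenone lactone (Cα R; C4 S), via lithium alkoxide 15 (not isolated)
Conditions: MeLi (1.05 equiv), THF, −78 °C, then 0 °C (1 h); AcOH (1.1 equiv)
Reagents that add atoms: methyllithium, [Li]C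
Why: 1,2-Addition of the organolithium to the more electrophilic squarate carbonyl (next to the amino-bearing carbon; the other is a vinylogous amide) anti to the proline ester, then alkoxide-to-ester lactonisation, which is geometrically possible only when the C4 oxygen and the ester are on the same face, so the D-proline α-carbon sets C4 and any trans adduct stays open and is removed.

Step 8
Reactants: 16 cis-fused cyclobutenone lactone, 9 ethyl 4-(3,5-dimethoxyphenyl)but-3-ynoate
Product: 17 p-quinol lactone (ring C dienone; Cα R; C4 R)
Conditions: Ni(cod)2 (10 mol %), IPr (1,3-bis(2,6-diisopropylphenyl)imidazol-2-ylidene, 10 mol %), toluene, 40 °C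
Reagents that add atoms: none
Why: Proposed new method: zerovalent nickel inserts into the strained, allylic and α-oxygenated acyl–C4 σ-bond of 16 to give a nickelacyclopentenone, alkyne 9 inserts into the Ni–acyl bond with the acyl carbon going to the CH2CO2Et-bearing carbon and nickel to the aryl-bearing carbon (the usual sense for aryl alkyl alkynes, and the quaternary C4 end is too hindered to insert), and C(sp3)–C(sp2) reductive elimination closes ring C, so the four-membered ring grows by two carbons at 40 °C without a thermal electrocyclic step, while C4 cannot invert because it stays locked in the cis lactone with Cα; the closest known reaction types are the nickel-catalysed cyclobutenone–alkyne benzannulation to phenols and the nickel-catalysed insertion of alkynes into cyclobutanones, neither shown for a 4,4-disubstituted 4-acyloxy-3-aminocyclobutenone that must give a non-aromatisable p-quinol.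

Step 9
Reactants: 17 p-quinol lactone
Product: 20 oxazolidine acid (C4 R; aminal C S), via dilithium dicarboxylate 18 (not isolated), via iminium zwitterion 19 (not isolated)
Conditions: LiOH (2.2 equiv), THF/H2O, 0 °C → rt; then MeCN/H2O, graphite anode, Pt cathode, undivided cell, constant current, 2.2 F/mol, 5 °C; then 1 M HCl to pH 3
Reagents that add atoms: lithium hydroxide, [Li+].[OH-]
Why: Saponification opens the lactone and the ethyl ester, and anodic two-electron decarboxylation of the α-amino carboxylate (Hofer–Moest reaction, easier than oxidation of the unactivated side-chain carboxylate) gives iminium 19, which the C4 hydroxyl closes to the oxazolidine, a net six-to-five ring contraction in which C4 sets the aminal carbon because only the epimer with the aminal H syn to the C4 methyl lets the planar-nitrogen pyrrolidine fuse without strain, and the acidic work-up equilibrates to it.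

Step 10
Reactants: 20 oxazolidine acid
Product: 23 CNP0528850.1 (target), via acid chloride 21 (not isolated), via O-methyl ketone 22 (not isolated)
Conditions: 1-chloro-N,N,2-trimethylprop-1-en-1-amine (1.2 equiv), CH2Cl2, 0 °C → rt; then BCl3 (3 equiv), CH2Cl2, −78 → 0 °C; aq. NaHCO3
Reagents that add atoms: none
Why: Intramolecular Friedel–Crafts acylation at the ring A carbon ortho/para to the two methoxy groups (both ortho positions are equivalent) closes ring B as the 9-keto-10H form, and BCl3 then cleaves only the methyl ether peri to the new C9 carbonyl through the six-membered boron chelate; no stereocentre is changed, and an aminal opened by the Lewis acid re-closes to the same strain-free epimer.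

**Compound list**
1 | resorcinol (benzene-1,3-diol) | Oc1cccc(O)c1 | starting material
2 | 1,3-dimethoxybenzene | COc1cccc(OC)c1 | intermediate
3 | 2-(3,5-dimethoxyphenyl)-4,4,5,5-tetramethyl-1,3,2-dioxaborolane | COc1cc(OC)cc(c1)B1OC(C)(C)C(C)(C)O1 | intermediate
4 | 1-bromo-3,5-dimethoxybenzene | COc1cc(Br)cc(OC)c1 | intermediate
5 | ethynyltrimethylsilane | C#C[Si](C)(C)C | starting material
6 | [(3,5-dimethoxyphenyl)ethynyl]trimethylsilane | COc1cc(OC)cc(c1)C#C[Si](C)(C)C | intermediate
7 | 1-ethynyl-3,5-dimethoxybenzene | COc1cc(OC)cc(c1)C#C | intermediate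
8 | ethyl diazoacetate | CCOC(=O)C=[N+]=[N-] | starting material
9 | ethyl 4-(3,5-dimethoxyphenyl)but-3-ynoate | CCOC(=O)CC#Cc1cc(OC)cc(OC)c1 | intermediate
10 | squaric acid (3,4-dihydroxycyclobut-3-ene-1,2-dione) | OC1=C(O)C(=O)C1=O | starting material
11 | dimethyl squarate (3,4-dimethoxycyclobut-3-ene-1,2-dione) | COC1=C(OC)C(=O)C1=O | intermediate
12 | D-proline ((R)-pyrrolidine-2-carboxylic acid) | OC(=O)[C@H]1CCCN1 | starting material
13 | D-proline methyl ester hydrochloride | Cl.COC(=O)[C@H]1CCCN1 | intermediate
14 | methyl (R)-1-(2-methoxy-3,4-dioxocyclobut-1-en-1-yl)pyrrolidine-2-carboxylate | COC1=C(N2CCC[C@@H]2C(=O)OC)C(=O)C1=O | intermediate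
15 | lithium (1S)-3-methoxy-2-[(2R)-2-(methoxycarbonyl)pyrrolidin-1-yl]-1-methyl-4-oxocyclobut-2-en-1-olate | [Li+].COC1=C(N2CCC[C@@H]2C(=O)OC)[C@](C)([O-])C1=O | intermediate
16 | tricyclic lactone: 2-methoxy-4-methylcyclobut-2-en-1-one with the D-proline nitrogen on C3 and the C4 oxygen lactonised with the proline carboxyl (six-membered 1,4-oxazin-2-one fused to the pyrrolidine and to C3–C4); Cα (R), C4 (S), lactone carbonyl and C4–O on the same face | COC1=C2N3CCC[C@@H]3C(=O)O[C@]2(C)C1=O | intermediate
17 | p-quinol lactone: cyclohexa-2,5-dien-1-one (ring C) with 2-OMe, the D-proline nitrogen on C3, 4-methyl, the C4 oxygen lactonised with the proline carboxyl, 3,5-dimethoxyphenyl on C4a and CH2CO2Et on C10a; Cα (R), C4 (R) | COC1=C2N3CCC[C@@H]3C(=O)O[C@]2(C)C(c2cc(OC)cc(OC)c2)=C(CC(=O)OCC)C1=O | intermediate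
18 | dilithium salt of the diacid from 17: free C4–OH, proline carboxylate and side-chain carboxylate; Cα (R), C4 (R) | [Li+].[Li+].COC1=C(N2CCC[C@@H]2C(=O)[O-])[C@](C)(O)C(c2cc(OC)cc(OC)c2)=C(CC(=O)[O-])C1=O | intermediate
19 | cyclic iminium (3,4-dihydro-2H-pyrrol-1-ium) zwitterion from 18 after loss of CO2 and two electrons: N+=CH in the five-membered ring, free C4–OH, side-chain carboxylate; C4 (R) | COC1=C([N+]2=CCCC2)[C@](C)(O)C(c2cc(OC)cc(OC)c2)=C(CC(=O)[O-])C1=O | intermediate
20 | oxazolidine acid: ring C dienone of the target with the pyrrolidine-fused oxazolidine across C3–N and C4–O, 3,5-dimethoxyphenyl on C4a and CH2CO2H on C10a; C4 (R), aminal carbon (S) | COC1=C2N3CCC[C@@H]3O[C@]2(C)C(c2cc(OC)cc(OC)c2)=C(CC(=O)O)C1=O | intermediate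
21 | acid chloride of 20 (CH2COCl on C10a); C4 (R), aminal carbon (S) | COC1=C2N3CCC[C@@H]3O[C@]2(C)C(c2cc(OC)cc(OC)c2)=C(CC(=O)Cl)C1=O | intermediate
22 | 8-O-methyl ether of the target (ring B closed, C9 ketone, C10 H2, 6,8-dimethoxy); C4 (R), aminal carbon (S) | COC1=C2N3CCC[C@@H]3O[C@]2(C)C2=C(CC(=O)c3c(OC)cc(OC)cc32)C1=O | intermediate
23 | CNP0528850.1: 8-hydroxy-2,6-dimethoxy-4-methyl-10H-phenanthrene-1,9-dione skeleton with a pyrrolidine-fused oxazolidine across C3–N and C4–O; C4 (R), aminal carbon (S) | COC1=C2N3CCC[C@@H]3O[C@]2(C)C2=C(CC(=O)c3c(O)cc(OC)cc32)C1=O | target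

**Step count and risks**
Total steps: 10. Longest linear sequence: 7 (steps 1, 2, 3, 4, 8, 9, 10).

The three steps most likely to fail:

The nickel ring expansion (step 8, the proposed new method) may give the regioisomeric dienone or stall at the hindered C4–C4a reductive elimination. The fallback uses known chemistry, sets out from 14 and 9 and comes back at 17. Compound 14 is treated with ClCo(PPh3)3 (monovalent cobalt) in benzene, and cobalt inserts into the dione C–C bond to give the maleoylcobalt complex F1. AgBF4 in MeCN in the presence of 9 then gives the benzoquinone F2 by alkyne insertion and reductive elimination, a known stoichiometric cyclobutenedione-to-quinone ring expansion; regioisomers are separated. MeLi (THF, −78 → 0 °C) adds to the C4 carbonyl of F2 (next to the amino-bearing carbon; the C1 carbonyl is the vinylogous amide), and the cis alkoxide lactonises onto the proline ester to give 17.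

The MeLi addition and lactonisation (step 7) may suffer from poor facial selectivity, attack on the methyl ester, or partial epimerisation of Cα by the methoxide released. The fallback sets out from 11 and 12 and comes back at 16. Free D-proline 12 and 11 (Et3N, MeOH) give the squaramide acid F3. MeMgBr (2.2 equiv, THF, −78 °C) adds to the same carbonyl with no ester and no alkoxide base in the flask, and gives the hydroxy acid F4 together with its C4 epimer. Carboxyl activation (2,4,6-trichlorobenzoyl chloride, Et3N, then DMAP, toluene) lactonises only F4 to 16, and the epimer is washed out as the acid. The stereocentre is thus secured by a separate resolving lactonisation, not by the addition–transesterification cascade.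

The endgame (step 10) may fail because BCl3 can also attack the C2 enol ether or the N,O-acetal, and the acid chloride may not cyclise cleanly. The fallback sets out from 20 and comes back at 22. Acid chloride 21, made as before, is treated with Et3N (toluene, 0 → 60 °C) in place of a Lewis acid. Dehydrochlorination gives the dienylketene F5, which closes ring B by 6π electrocyclisation onto ring A and tautomerises to ketone 22. Compound 22 is isolated, and its peri methyl ether is cleaved with MgI2 etherate (Et2O/toluene, 60 °C) to give 23.

**Further compounds**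
F1 | step 8 | maleoylcobalt complex CoCl(PPh3)2(C11H13NO5) from 14 (cobaltacyclopentenedione, trivalent cobalt) | COC1=C(N2CCC[C@@H]2C(=O)OC)C(=O)[Co-2](Cl)([P+](c2ccccc2)(c2ccccc2)c2ccccc2)([P+](c2ccccc2)(c2ccccc2)c2ccccc2)C1=O
F2 | step 8 | methyl (R)-1-[5-(3,5-dimethoxyphenyl)-4-(2-ethoxy-2-oxoethyl)-2-methoxy-3,6-dioxocyclohexa-1,4-dien-1-yl]pyrrolidine-2-carboxylate | COC1=C(N2CCC[C@@H]2C(=O)OC)C(=O)C(c2cc(OC)cc(OC)c2)=C(CC(=O)OCC)C1=O
F3 | step 7 | (R)-1-(2-methoxy-3,4-dioxocyclobut-1-en-1-yl)pyrrolidine-2-carboxylic acid | COC1=C(N2CCC[C@@H]2C(=O)O)C(=O)C1=O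
F4 | step 7 | (R)-1-[(4S)-4-hydroxy-2-methoxy-4-methyl-3-oxocyclobut-1-en-1-yl]pyrrolidine-2-carboxylic acid | COC1=C(N2CCC[C@@H]2C(=O)O)[C@](C)(O)C1=O
F5 | step 10 | dienylketene from 21 (CH=C=O on C10a); C4 (R), aminal carbon (S) | COC1=C2N3CCC[C@@H]3O[C@]2(C)C(c2cc(OC)cc(OC)c2)=C(C=C=O)C1=O
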